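**Retrosynthetic overview**

1. Target 27 ⇐ quinone 26 ⇐ trimethyl ether 25 ⇐ 3-oxo lactone 22. The hydroquinone is unveiled last ((NH4)2Ce(NO3)6, then Na2S2O4); the C3 carbonyl, the activating group of the key step, is removed through its tosylhydrazone.
2. 22 ⇐ bromo β-keto ester 20. One Michael/alkylation [3+3] annulation makes C4–C5 and C1–C2, closes the δ-lactone ring and ring A together, sets C4 and C5, and funnels the ester α-epimers into one product.
3. Enabling feature: C10 is a quaternary carbon that carries two one-carbon arms (C1 and C20) and is bonded to C5, the β-carbon of the C7 aryl ketone. Ring A and the lactone ring share C4–C5–C10 as a 2-oxabicyclo[3.3.1]nonane, so a 2-methylacetoacetyl group on the C20 oxygen reaches C5 with C4 and the C1 arm with C2.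
4. 20 ⇐ bromohydrin 18 ⇐ achiral spiro-oxetane 16 (catalytic enantioselective ring opening sets C10) ⇐ prochiral diol 13 ⇐ tetralone malonate 11 ⇐ keto malonate 10 (radical arylation closes ring B at C9–C10) ⇐ arene 5 + 3-chloropropanoyl chloride + diethyl malonate.
5. Ring order: ring C is bought as an arene, ring B is closed second, the lactone ring and ring A are closed together in the key step.

Key step: step 12

Remark: atom numbers C1–C20 are abietane numbers. Ring A = C1–C5 and C10; ring B = C5–C10; ring C = C8, C9, C11–C14; C18 = methyl on C4; C19 = lactone carbonyl on C4; C20 = OCH2 on C10.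

Assumption: the sense of induction of the squaramide-catalysed oxetane opening (step 10) is not predicted here; the catalyst antipode that delivers (S)-18 is used.

**Route**

Step 1
Reactants: 1 1,2,4-trimethoxybenzene; 2 acetone
Product: 4 2-(2,3,6-trimethoxyphenyl)propan-2-ol, via (2,3,6-trimethoxyphenyl)lithium 3 (not isolated)
Conditions: n-BuLi, THF, 0 °C → rt; acetone, −78 °C → rt; H2O
Reagents that add atoms: none
Why: Directed ortho-lithiation should take place at the ring CH flanked by two methoxy groups, and the aryllithium adds to the ketone.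

Step 2
Reactants: 4 2-(2,3,6-trimethoxyphenyl)propan-2-ol
Product: 5 2-isopropyl-1,3,4-trimethoxybenzene
Conditions: Et3SiH, CF3CO2H, CH2Cl2, 0 °C → rt
Reagents that add atoms: none
Why: Ionic hydrogenation: the acid ionises the tertiary benzylic alcohol to a cation stabilised by two ortho methoxy groups and the silane delivers hydride.

Step 3
Reactants: 5 2-isopropyl-1,3,4-trimethoxybenzene; 6 3-chloropropanoyl chloride
Product: 7 3-chloro-1-(3-isopropyl-2,4,5-trimethoxyphenyl)propan-1-one
Conditions: AlCl3, CH2Cl2, −10 → 0 °C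
Reagents that add atoms: none
Why: Friedel–Crafts acylation should go to the ring CH that is ortho to one methoxy group and para to another (the other CH is ortho to only one), which puts C7 on C8; low temperature keeps the ortho methoxy group and the β-chloride intact.

Step 4
Reactants: 7 3-chloro-1-(3-isopropyl-2,4,5-trimethoxyphenyl)propan-1-one; 8 diethyl malonate
Product: 10 diethyl 2-[3-(3-isopropyl-2,4,5-trimethoxyphenyl)-3-oxopropyl]malonate, via aryl vinyl ketone 9 (not isolated)
Conditions: NaOEt, diethyl malonate (excess), EtOH, 0 °C → rt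
Reagents that add atoms: none
Why: Ethoxide eliminates HCl to the enone, which takes up the malonate anion by Michael addition (C5–C10 bond); excess malonate suppresses double addition.

Step 5
Reactants: 10 diethyl 2-[3-(3-isopropyl-2,4,5-trimethoxyphenyl)-3-oxopropyl]malonate
Product: 11 diethyl 6-isopropyl-5,7,8-trimethoxy-4-oxo-3,4-dihydronaphthalene-1,1(2H)-dicarboxylate
Conditions: Mn(OAc)3·2H2O, AcOH, 70 °C
Reagents that add atoms: none
Why: Trivalent manganese oxidises the malonate, the only readily enolised site, to an electrophilic malonyl radical that attacks the electron-rich ring at its one free position (C9) and closes ring B; a second oxidation and proton loss restore the arene (oxidative radical aromatic substitution of aryl-tethered malonates).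

Step 6
Reactants: 11 diethyl 6-isopropyl-5,7,8-trimethoxy-4-oxo-3,4-dihydronaphthalene-1,1(2H)-dicarboxylate
Product: 12 (±)-4,4-bis(hydroxymethyl)-7-isopropyl-5,6,8-trimethoxy-1,2,3,4-tetrahydronaphthalen-1-ol
Conditions: LiAlH4, THF, 0 °C → reflux; aqueous work-up
Reagents that add atoms: none
Why: Exhaustive hydride reduction of both esters and the ketone avoids any chemoselectivity problem; the carbinol centre is erased in the next step.

Step 7
Reactants: 12 (±)-4,4-bis(hydroxymethyl)-7-isopropyl-5,6,8-trimethoxy-1,2,3,4-tetrahydronaphthalen-1-ol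
Product: 13 4,4-bis(hydroxymethyl)-7-isopropyl-5,6,8-trimethoxy-3,4-dihydronaphthalen-1(2H)-one
Conditions: MnO2, CH2Cl2, rt
Reagents that add atoms: none
Why: Activated MnO2 oxidises only the benzylic secondary alcohol and should leave the two neopentyl primary alcohols untouched, giving the prochiral diol.

Step 8
Reactants: 13 4,4-bis(hydroxymethyl)-7-isopropyl-5,6,8-trimethoxy-3,4-dihydronaphthalen-1(2H)-one
Product: 15 6'-isopropyl-5',7',8'-trimethoxy-2',3'-dihydro-4'H-spiro[oxetane-3,1'-naphthalen]-4'-one, via monotosylate 14 (not isolated)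
Conditions: TsCl (1.05 equiv), pyridine, CH2Cl2, 0 °C; then t-BuOK, THF, 0 → 25 °C
Reagents that add atoms: none
Why: Monosulfonylation and intramolecular Williamson etherification (4-exo-tet, helped by the gem-disubstitution at C10) give an achiral oxetane, so the statistical choice of arm is irrelevant; it is done on the tetralone because the alkoxide of a 4-(hydroxymethyl)naphthalen-1(4H)-one could expel formaldehyde and aromatise.

Step 9
Reactants: 15 6'-isopropyl-5',7',8'-trimethoxy-2',3'-dihydro-4'H-spiro[oxetane-3,1'-naphthalen]-4'-one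
Product: 16 6'-isopropyl-5',7',8'-trimethoxy-4'H-spiro[oxetane-3,1'-naphthalen]-4'-one
Conditions: IBX (2-iodoxybenzoic acid), DMSO, 75 °C
Reagents that add atoms: none
Why: IBX-mediated α,β-dehydrogenation of the aryl ketone should give the C5=C6 enone; C10 is quaternary, so the ring cannot aromatise, and no oxidisable OH is present.

Step 10
Reactants: 16 6'-isopropyl-5',7',8'-trimethoxy-4'H-spiro[oxetane-3,1'-naphthalen]-4'-one
Product: 18 (4S)-4-(bromomethyl)-4-(hydroxymethyl)-7-isopropyl-5,6,8-trimethoxynaphthalen-1(4H)-one, via silyl ether 17 (not isolated)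
Conditions: Me3SiBr, chiral arylpyrrolidine-derived squaramide hydrogen-bond donor (10 mol %), t-BuOMe, −78 → −40 °C; then aqueous citric acid, THF
Reagents that add atoms: bromotrimethylsilane, C[Si](C)(C)Br
Why: Catalytic enantioselective desymmetrising ring opening of a 3,3-disubstituted oxetane: catalyst-bound bromide attacks one of the two enantiotopic CH2 groups of the silylated oxetane, which sets C10 (the bromomethyl arm becomes C1, the hydroxymethyl arm C20) without any base.

Step 11
Reactants: 18 (4S)-4-(bromomethyl)-4-(hydroxymethyl)-7-isopropyl-5,6,8-trimethoxynaphthalen-1(4H)-one; 19 ethyl 2-methyl-3-oxobutanoate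
Product: 20 [(1S)-1-(bromomethyl)-6-isopropyl-5,7,8-trimethoxy-4-oxo-1,4-dihydronaphthalen-1-yl]methyl (2RS)-2-methyl-3-oxobutanoate
Conditions: 19 (excess), xylenes, 135 °C, EtOH distilled off
Reagents that add atoms: none
Why: Thermal transacylation of the β-keto ester through methyl(acetyl)ketene should acylate the neopentyl alcohol under neutral conditions, so no alkoxide forms on the enone; the ester α-carbon is a mixture of epimers, which the next step makes irrelevant.

Step 12
Reactants: 20 [(1S)-1-(bromomethyl)-6-isopropyl-5,7,8-trimethoxy-4-oxo-1,4-dihydronaphthalen-1-yl]methyl (2RS)-2-methyl-3-oxobutanoate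
Product: 22 (4R,5R,10R)-11,12,14-trimethoxy-3,7-dioxoabieta-8,11,13-trien-19,20-olide, via Michael adduct 21 (not isolated)
Conditions: DBU (0.2 equiv), THF, 25 °C; then t-BuOK (3 equiv), t-BuOH, 60 °C
Reagents that add atoms: none
Why: Catalytic DBU forms the β-keto ester enolate of 20, whose C4 adds reversibly to C5 of the ring B enone (intramolecular Michael addition) to give 21; t-BuOK then enolises the acetyl group toward C2, the only enolisable side of the C3 ketone once C4 is quaternary, and this enolate displaces bromide at C1 (intramolecular SN2), the whole being a Michael/alkylation [3+3] annulation. The closest known reaction types are the intramolecular Michael addition of ester-tethered β-keto esters to cyclohexenones and cyclohexadienones and the ring-forming alkylation of ketone enolates by neopentyl-type primary halides. The δ-lactone ring closes 6-exo-trig (C4 onto C5) and ring A closes 6-(enolendo)-exo-tet (C2 onto C1), which together give the 2-oxabicyclo[3.3.1]nonane. C5 is controlled by the three-atom ester tether, which can deliver C4 only to the enone face that carries C20 (cis-fused lactone, H-5 anti to C20, hence the trans A/B junction), and C4 is controlled by the bicycle, since only the Michael epimer whose acetyl group is syn to the bromomethyl arm can reach C1. The step is stereoconvergent: both α-epimers of 20 pass through one enolate, and the unproductive C4 epimer of 21 returns through retro-Michael/Michael equilibration while the productive one is drained by the irreversible alkylation. The selectivity needed is C-alkylation from C2 instead of O-alkylation or alkylation from C4: six-membered enolendo closure favours carbon, and the stabilised, fully substituted C4 enolate is a poor nucleophile toward a neopentyl carbon.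

Step 13
Reactants: 22 (4R,5R,10R)-11,12,14-trimethoxy-3,7-dioxoabieta-8,11,13-trien-19,20-olide
Product: 23 (4R,5R,10R)-11,12,14-trimethoxy-3,7-dioxoabieta-8,11,13-trien-19,20-olide 3-(4-methylbenzenesulfonyl)hydrazone (C=N geometry not defined)
Conditions: TsNHNH2, EtOH, 60 °C
Reagents that add atoms: 4-methylbenzenesulfonohydrazide, Cc1ccc(S(=O)(=O)NN)cc1
Why: Hydrazone condensation should select the dialkyl C3 ketone, because the C7 ketone is conjugated with an electron-rich ring and flanked by the C14 methoxy group.

Step 14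
Reactants: 23 the 3-tosylhydrazone of 22
Product: 25 (4S,5R,10R)-11,12,14-trimethoxy-7-oxoabieta-8,11,13-trien-19,20-olide, via N-boryl tosylhydrazine 24 (not isolated)
Conditions: catecholborane, CHCl3, 0 °C; then NaOAc·3H2O, reflux
Reagents that add atoms: none
Why: Tosylhydrazone reduction: hydride adds to C=N, acetate then releases sulfinate, and the diazene loses N2 to leave CH2 at C3; the lactone and the deactivated aryl ketone should survive, and C4 changes descriptor only through the priority change.

Step 15
Reactants: 25 (4S,5R,10R)-11,12,14-trimethoxy-7-oxoabieta-8,11,13-trien-19,20-olide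
Product: 26 (4S,5R,10R)-12-methoxy-7,11,14-trioxoabieta-8,12-dien-19,20-olide
Conditions: (NH4)2Ce(NO3)6, MeCN/H2O, 0 °C
Reagents that add atoms: water, O
Why: Oxidative demethylation: tetravalent cerium oxidises the para-dimethoxy pair (C11/C14) to the para-quinone by ipso attack of water and loss of methanol, while the C12 methoxy group, which has no para oxygen partner, stays as a vinylogous ester.

Step 16
Reactants: 26 (4S,5R,10R)-12-methoxy-7,11,14-trioxoabieta-8,12-dien-19,20-olide
Product: 27 (4S,5R,10R)-11,14-dihydroxy-12-methoxy-7-oxoabieta-8,11,13-trien-19,20-olide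
Conditions: Na2S2O4, EtOAc/H2O, 25 °C, under argon
Reagents that add atoms: none
Why: Dithionite reduces the quinone to the hydroquinone without touching the ketone or lactone; the C14 hydroxyl is held by a hydrogen bond to the C7 ketone.

**Compound list**

1 | 1,2,4-trimethoxybenzene | COc1ccc(OC)c(OC)c1 | starting material
2 | acetone | CC(C)=O | starting material
3 | (2,3,6-trimethoxyphenyl)lithium | [Li]c1c(OC)ccc(OC)c1OC | intermediate
4 | 2-(2,3,6-trimethoxyphenyl)propan-2-ol | CC(C)(O)c1c(OC)ccc(OC)c1OC | intermediate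
5 | 2-isopropyl-1,3,4-trimethoxybenzene | CC(C)c1c(OC)ccc(OC)c1OC | intermediate
6 | 3-chloropropanoyl chloride | O=C(Cl)CCCl | starting material
7 | 3-chloro-1-(3-isopropyl-2,4,5-trimethoxyphenyl)propan-1-one | CC(C)c1c(OC)c(OC)cc(C(=O)CCCl)c1OC | intermediate
8 | diethyl malonate | CCOC(=O)CC(=O)OCC | starting material
9 | 1-(3-isopropyl-2,4,5-trimethoxyphenyl)prop-2-en-1-one | CC(C)c1c(OC)c(OC)cc(C(=O)C=C)c1OC | intermediate
10 | diethyl 2-[3-(3-isopropyl-2,4,5-trimethoxyphenyl)-3-oxopropyl]malonate | CCOC(=O)C(CCC(=O)c1cc(OC)c(OC)c(C(C)C)c1OC)C(=O)OCC | intermediate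
11 | diethyl 6-isopropyl-5,7,8-trimethoxy-4-oxo-3,4-dihydronaphthalene-1,1(2H)-dicarboxylate | CCOC(=O)C1(C(=O)OCC)CCC(=O)c2c1c(OC)c(OC)c(C(C)C)c2OC | intermediate
12 | (±)-4,4-bis(hydroxymethyl)-7-isopropyl-5,6,8-trimethoxy-1,2,3,4-tetrahydronaphthalen-1-ol | OCC1(CO)CCC(O)c2c1c(OC)c(OC)c(C(C)C)c2OC | intermediate
13 | 4,4-bis(hydroxymethyl)-7-isopropyl-5,6,8-trimethoxy-3,4-dihydronaphthalen-1(2H)-one | OCC1(CO)CCC(=O)c2c1c(OC)c(OC)c(C(C)C)c2OC | intermediate
14 | (±)-[1-(hydroxymethyl)-6-isopropyl-5,7,8-trimethoxy-4-oxo-1,2,3,4-tetrahydronaphthalen-1-yl]methyl 4-methylbenzenesulfonate | Cc1ccc(S(=O)(=O)OCC2(CO)CCC(=O)c3c2c(OC)c(OC)c(C(C)C)c3OC)cc1 | intermediate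
15 | 6'-isopropyl-5',7',8'-trimethoxy-2',3'-dihydro-4'H-spiro[oxetane-3,1'-naphthalen]-4'-one | O=C1CCC2(COC2)c3c1c(OC)c(C(C)C)c(OC)c3OC | intermediate
16 | 6'-isopropyl-5',7',8'-trimethoxy-4'H-spiro[oxetane-3,1'-naphthalen]-4'-one | O=C1C=CC2(COC2)c3c1c(OC)c(C(C)C)c(OC)c3OC | intermediate
17 | (4S)-4-(bromomethyl)-7-isopropyl-5,6,8-trimethoxy-4-[(trimethylsilyloxy)methyl]naphthalen-1(4H)-one | C[Si](C)(C)OC[C@]1(CBr)C=CC(=O)c2c1c(OC)c(OC)c(C(C)C)c2OC | intermediate
18 | (4S)-4-(bromomethyl)-4-(hydroxymethyl)-7-isopropyl-5,6,8-trimethoxynaphthalen-1(4H)-one | OC[C@]1(CBr)C=CC(=O)c2c1c(OC)c(OC)c(C(C)C)c2OC | intermediate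
19 | ethyl 2-methyl-3-oxobutanoate | CCOC(=O)C(C)C(C)=O | starting material
20 | [(1S)-1-(bromomethyl)-6-isopropyl-5,7,8-trimethoxy-4-oxo-1,4-dihydronaphthalen-1-yl]methyl (2RS)-2-methyl-3-oxobutanoate | CC(=O)C(C)C(=O)OC[C@]1(CBr)C=CC(=O)c2c1c(OC)c(OC)c(C(C)C)c2OC | intermediate
21 | (4R,5S,10S)-1-bromo-11,12,14-trimethoxy-3,7-dioxo-1,2-secoabieta-8,11,13-trien-19,20-olide (cis-fused δ-lactone on ring B; productive C4 epimer, acetyl syn to the bromomethyl arm) | COc1c(OC)c2c(c(OC)c1C(C)C)C(=O)C[C@@H]1[C@@]2(CBr)COC(=O)[C@@]1(C)C(C)=O | intermediate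
22 | (4R,5R,10R)-11,12,14-trimethoxy-3,7-dioxoabieta-8,11,13-trien-19,20-olide | COc1c(OC)c2c(c(OC)c1C(C)C)C(=O)C[C@@H]1[C@]23CCC(=O)[C@]1(C)C(=O)OC3 | intermediate
23 | (4R,5R,10R)-11,12,14-trimethoxy-3,7-dioxoabieta-8,11,13-trien-19,20-olide 3-(4-methylbenzenesulfonyl)hydrazone | COc1c(OC)c2c(c(OC)c1C(C)C)C(=O)C[C@@H]1[C@]23CCC(=NNS(=O)(=O)c4ccc(C)cc4)[C@]1(C)C(=O)OC3 | intermediate
24 | (4R,5R,10R)-3-[1-(1,3,2-benzodioxaborol-2-yl)-2-(4-methylbenzenesulfonyl)hydrazinyl]-11,12,14-trimethoxy-7-oxoabieta-8,11,13-trien-19,20-olide (C3 epimers) | COc1c(OC)c2c(c(OC)c1C(C)C)C(=O)C[C@@H]1[C@]23CCC(N(NS(=O)(=O)c4ccc(C)cc4)B4Oc5ccccc5O4)[C@]1(C)C(=O)OC3 | intermediate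
25 | (4S,5R,10R)-11,12,14-trimethoxy-7-oxoabieta-8,11,13-trien-19,20-olide | COc1c(OC)c2c(c(OC)c1C(C)C)C(=O)C[C@@H]1[C@]23CCC[C@]1(C)C(=O)OC3 | intermediate
26 | (4S,5R,10R)-12-methoxy-7,11,14-trioxoabieta-8,12-dien-19,20-olide | COC1=C(C(C)C)C(=O)C2=C(C1=O)[C@]34CCC[C@](C)(C(=O)OC3)[C@@H]4CC2=O | intermediate
27 | (4S,5R,10R)-11,14-dihydroxy-12-methoxy-7-oxoabieta-8,11,13-trien-19,20-olide (CNP0159814.2) | COc1c(O)c2c(c(O)c1C(C)C)C(=O)C[C@@H]1[C@]23CCC[C@]1(C)C(=O)OC3 | target

**Step count and risks**

Total step count: 16. Longest linear sequence: 16 steps (from 1).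

Steps most likely to fail:

Step 12. Ring A closure may fail through O-alkylation of the C3 enolate, through slow substitution at the neopentyl C1, or through retro-Michael loss of 21 before alkylation. Fallback, from 20 back to 22: only the DBU stage is run and the Michael adduct 21 is isolated. TMSOTf/Et3N converts both ketones into the bis(silyl enol ether) F1. Bu3SnH (slow addition) and AIBN in benzene at 80 °C generate the C1 radical, which should close ring A by 6-endo attack on the CH2 terminus of the 2-silyloxyalkene, the usual mode for 5-silyloxyhex-5-enyl radicals, to give the 3-silyloxy tetracycle F2. Aqueous HCl gives the 3-hydroxy 7-ketone F3, and DMP oxidation returns 22. The unproductive C4 epimer of 21 is re-equilibrated with DBU.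

Step 5. The electron-rich arene may be over-oxidised by trivalent manganese, or the malonyl radical may add too slowly next to the acyl group. Fallback, from 10 back to 11: NBS in MeCN brominates the one free ring position to give the aryl bromide F4. Pd(OAc)2/t-Bu3P with Cs2CO3 in toluene at 90 °C then closes ring B by intramolecular α-arylation of the malonate (zerovalent palladium inserts into the C–Br bond), giving 11.

Step 10. The catalyst may discriminate poorly between the two oxetane CH2 groups (low enantioselectivity), or bromide may add reversibly to the enone. Fallback, from 16 back to 18: the oxetane is opened without the chiral catalyst (Me3SiBr, CH2Cl2, −78 °C; aqueous citric acid) to give the racemate, that is 18 together with its enantiomer, the (4R)-bromohydrin F5. Preparative chromatography on a chiral stationary phase separates them, and 18 goes on.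

Further compounds

F1 | step 12 | (4R,5S,10S)-1-bromo-11,12,14-trimethoxy-3,7-bis(trimethylsilyloxy)-1,2-secoabieta-2,6,8,11,13-pentaen-19,20-olide | COc1c(OC)c2c(c(OC)c1C(C)C)C(O[Si](C)(C)C)=C[C@@H]1[C@@]2(CBr)COC(=O)[C@@]1(C)C(=C)O[Si](C)(C)C
F2 | step 12 | 11,12,14-trimethoxy-3,7-bis(trimethylsilyloxy)abieta-6,8,11,13-tetraen-19,20-olide (C3 epimers) | COc1c(OC)c2c(c(OC)c1C(C)C)C(O[Si](C)(C)C)=C[C@@H]1[C@]23CCC(O[Si](C)(C)C)[C@]1(C)C(=O)OC3
F3 | step 12 | 3-hydroxy-11,12,14-trimethoxy-7-oxoabieta-8,11,13-trien-19,20-olide (C3 epimers) | COc1c(OC)c2c(c(OC)c1C(C)C)C(=O)C[C@@H]1[C@]23CCC(O)[C@]1(C)C(=O)OC3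
F4 | step 5 | diethyl 2-[3-(2-bromo-5-isopropyl-3,4,6-trimethoxyphenyl)-3-oxopropyl]malonate | CCOC(=O)C(CCC(=O)c1c(Br)c(OC)c(OC)c(C(C)C)c1OC)C(=O)OCC
F5 | step 10 | (4R)-4-(bromomethyl)-4-(hydroxymethyl)-7-isopropyl-5,6,8-trimethoxynaphthalen-1(4H)-one | OC[C@@]1(CBr)C=CC(=O)c2c1c(OC)c(OC)c(C(C)C)c2OC
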